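## Retrosynthetic overview
1. Target ⇒ MOM removal ⇒ suprafacial α-ketol 1,2-shift. The C15 chain moves from C4 to C3 of a (2S,4S)-2-chloro-4-hydroxy-2-methylnaphthalene-1,3-dione, so the C4 configuration passes to C3.
2. That dione ⇒ C2-methylation anti to the chain ⇒ (4S)-2-chloro-3,4-dihydroxynaphthalen-1(4H)-one ⇒ catalytic enantioselective hydroxylative dearomatisation at C4 of a 2-chloro-4-alkylnaphthalene-1,3-diol (new step).
3. Naphthalenediol ⇒ intramolecular Claisen closure, then NCS ⇒ bis-MOM methyl orsellinate functionalised twice at its benzylic carbon (C15 allylic bromide, then acetyl Weinreb amide).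
4. C15 bromide ⇒ PBr3 transposition of a tertiary allylic alcohol ⇒ MeLi on a 2-methylene ester ⇒ carboalumination of a C8 enyne and Pd coupling with methyl 2-(bromomethyl)acrylate.
5. Ring order: the resorcinol ring is formed first (self-condensation of methyl acetoacetate), then the second carbocycle (Claisen closure).

Conventions: ring atoms carry the 1,3,6,8-tetrahydroxynaphthalene numbering throughout (C1 is peri to the 8-oxygen); R* = (4E)-5,9-dimethyl-2-(propan-2-ylidene)deca-4,8-dien-1-yl, i.e. CH2–C(=CMe2)–CH2–CH=C(Me)–CH2CH2–CH=CMe2; the pipecolic-acid-derived ligand of step 10 is used as whichever enantiomer delivers the 4S product in a first screen.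

## Route

Step 1
Reactants: 1 5-bromo-2-methylpent-2-ene; 2 lithium acetylide–ethylenediamine complex
Product: 3 6-methylhept-5-en-1-yne
Conditions: DMSO, 0 °C → rt
Reagents that add atoms: none
Why: SN2 alkynylation of an unhindered primary bromide by lithium acetylide in DMSO is a standard route to terminal alkynes, and the remote trisubstituted alkene is inert.

Step 2
Reactants: 3 6-methylhept-5-en-1-yne; 4 methyl 2-(bromomethyl)acrylate
Product: 6 methyl (4E)-5,9-dimethyl-2-methylidenedeca-4,8-dienoate, via alkenylalane 5 (not isolated)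
Conditions: Me3Al (2 equiv), Cp2ZrCl2 (20 mol%), CH2Cl2, 0 °C → rt; volatiles off; THF, 4, Pd(PPh3)4 (3 mol%), 0 °C → rt
Reagents that add atoms: trimethylaluminium, C[Al](C)C
Why: Negishi Zr-catalysed methylalumination adds Me and Al syn with Al at the terminus (>98% E), and the alkenylalane couples with retention with the allylic bromide under Pd(0) (Negishi alkenyl–allyl coupling), where attack at either allyl terminus gives the same product.

Step 3
Reactants: 6 methyl (4E)-5,9-dimethyl-2-methylidenedeca-4,8-dienoate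
Product: 7 (5E)-2,6,10-trimethyl-3-methylideneundeca-5,9-dien-2-ol
Conditions: MeLi (2.3 equiv), Et2O, −78 → 0 °C; then H2O
Reagents that add atoms: methyllithium, [Li]C
Why: Double 1,2-addition of a hard organolithium to an ester gives the dimethyl carbinol, because MeLi attacks the carbonyl of the α-substituted acrylate and of the transient enone rather than the β-carbon.

Step 4
Reactants: 7 (5E)-2,6,10-trimethyl-3-methylideneundeca-5,9-dien-2-ol
Product: 8 (5E)-3-(bromomethyl)-2,6,10-trimethylundeca-2,5,9-triene (R*–Br)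
Conditions: PBr3 (0.4 equiv), pyridine (cat.), Et2O, −10 °C
Reagents that add atoms: phosphorus tribromide, BrP(Br)Br
Why: Bromination of a tertiary allylic alcohol with allylic transposition (SN2′ or ion pair) gives the favoured primary bromide with the tetrasubstituted alkene, as in 2-methylbut-3-en-2-ol → prenyl bromide.

Step 5
Reactants: 9 methyl acetoacetate (2 equiv)
Product: 10 methyl 2,4-dihydroxy-6-methylbenzoate (methyl orsellinate)
Conditions: NaH, then n-BuLi, THF, −78 °C → reflux; aq HCl
Reagents that add atoms: none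
Why: The Weiler dianion of one molecule is C-acylated by the ester of a second (Claisen condensation), and the resulting 3,5,7-trioxo ester closes by aldol condensation and aromatises, a known polyketide-type resorcylate synthesis.

Step 6
Reactants: 10 methyl 2,4-dihydroxy-6-methylbenzoate
Product: 11 methyl 2,4-bis(methoxymethoxy)-6-methylbenzoate
Conditions: NaH (2.5 equiv), MOMCl (2.5 equiv), DMF, 0 °C → rt
Reagents that add atoms: chloromethyl methyl ether, COCCl
Why: Williamson-type O-alkylation of both phenoxides (NaH also frees the chelated 2-OH) gives acetal ethers that are inert to amide bases and alkoxides.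

Step 7
Reactants: 11 methyl 2,4-bis(methoxymethoxy)-6-methylbenzoate; 8 R*–Br
Product: 12 methyl 2,4-bis(methoxymethoxy)-6-[(5E)-6,10-dimethyl-3-(propan-2-ylidene)undeca-5,9-dien-1-yl]benzoate (ArCH2–R*)
Conditions: LDA (1.2 equiv), THF, −78 °C; 8, −78 → −30 °C
Reagents that add atoms: none
Why: Lateral lithiation of the o-toluate gives the ester-stabilised benzylic anion, which displaces the primary allylic bromide by SN2 and fixes the chain at the future C4 without regiochemical ambiguity.

Step 8
Reactants: 12 ArCH2–R* benzoate; 13 N-methoxy-N-methylacetamide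
Product: 14 methyl 2,4-bis(methoxymethoxy)-6-[(7E)-8,12-dimethyl-2-oxo-5-(propan-2-ylidene)trideca-7,11-dien-3-yl]benzoate (ArCH(R*)C(O)CH3, racemic)
Conditions: LDA (1.5 equiv), THF, −78 °C; 13; AcOH quench
Reagents that add atoms: none
Why: A second lateral lithiation followed by Weinreb ketone synthesis stops at the chelated tetrahedral adduct, so there is no over-addition or proton quench, and the racemic benzylic stereocentre is erased in step 9.

Step 9
Reactants: 14 ArCH(R*)C(O)CH3 benzoate
Product: 16 2-chloro-6,8-bis(methoxymethoxy)-4-R*-naphthalene-1,3-diol, via naphthalene-1,3-diol 15 (not isolated)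
Conditions: KOt-Bu (2.2 equiv), THF, 0 °C → rt, Ar; AcOH (2.2 equiv), then NCS (1.0 equiv), 0 °C
Reagents that add atoms: N-chlorosuccinimide, O=C1CCC(=O)N1Cl
Why: Under equilibrating base only the methyl-side enolate can close a six-membered ring onto the ester (Dieckmann-type intramolecular Claisen condensation) with the naphthalenediolate as sink, and the air-sensitive diol is chlorinated in the same flask by SEAr at C2, the only free position of the diol ring.

Step 10
Reactants: 16 2-chloro-6,8-bis(methoxymethoxy)-4-R*-naphthalene-1,3-diol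
Product: 17 (4S)-2-chloro-3,4-dihydroxy-6,8-bis(methoxymethoxy)-4-R*-naphthalen-1(4H)-one
Conditions: Sc(OTf)3 (10 mol%), C2-symmetric N,N′-dioxide ligand (pipecolic acid core, 2,6-diisopropylanilide arms, C3 linker; 10 mol%, the enantiomer that gives the 4S alcohol), (±)-3-phenyl-2-(phenylsulfonyl)oxaziridine (1.2 equiv), 4 Å MS, CH2Cl2, −20 °C, Ar
Reagents that add atoms: 3-phenyl-2-(phenylsulfonyl)oxaziridine, O=S(=O)(c1ccccc1)N1OC1c1ccccc1
Why: Proposed new method: catalytic enantioselective hydroxylative dearomatisation of a 2-halo-4-alkylnaphthalene-1,3-diol, in which the Sc(III)-bound C3 naphtholate attacks the oxaziridine oxygen through C4 (the most nucleophilic carbon, pushed by O3 ortho and O1 para with the benzo ring kept aromatic) in an SN2-type O-transfer on the face left open by the anilide arms, setting 4S; no aryloxenium ion forms, so the tetrasubstituted alkene cannot start a cationic cyclisation, the oxaziridine does not epoxidise alkenes at −20 °C, and C2 is blocked by Cl against a second oxidation; the closest known reactions are the Sc(III)/N,N′-dioxide-catalysed hydroxylative dearomatisation of 1-alkyl-2-naphthols with oxaziridines and the Davis enolate oxidation.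

Step 11
Reactants: 17 (4S)-2-chloro-3,4-dihydroxy-6,8-bis(methoxymethoxy)-4-R*-naphthalen-1(4H)-one
Product: 18 (2S,4S)-2-chloro-4-hydroxy-6,8-bis(methoxymethoxy)-2-methyl-4-R*-naphthalene-1,3(2H,4H)-dione
Conditions: MeI (10 equiv), KHCO3 (1.1 equiv), CF3CH2OH, 30 °C, dark
Reagents that add atoms: iodomethane, CI
Why: C-alkylation of the ambident 2-chloro-1,3-diketonate with soft MeI is favoured by Kornblum-type solvent control (the protic fluorinated solvent hydrogen-bonds the enolate oxygens), and MeI approaches C2 anti to the pseudo-axial C4 chain, so CH3 ends cis to the C4–OH and Cl cis to R*, while bicarbonate is too weak to ionise the tertiary alcohol.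

Step 12
Reactants: 18 (2S,4S)-2-chloro-4-hydroxy-6,8-bis(methoxymethoxy)-2-methyl-4-R*-naphthalene-1,3(2H,4H)-dione
Product: 20 (2R,3S)-2-chloro-3,6,8-trihydroxy-2-methyl-3-R*-2,3-dihydronaphthalene-1,4-dione (target), via MOM-protected ketol 19 (not isolated)
Conditions: PhMe, 110 °C, 8 h; cool; MeOH, p-TsOH·H2O (20 mol%), 45 °C
Reagents that add atoms: none
Why: In the α-ketol (acyloin) rearrangement the C4–OH proton passes to the now non-enolisable C3 ketone while R*, perpendicular to that carbonyl, shifts suprafacially from C4 to C3, driven by formation of the conjugated aryl ketone; this turns 4S into 3S with R* still cis to Cl and leaves the quaternary C2 untouched, and acid-catalysed acetal exchange with MeOH then frees the two carbonyl-activated phenols under conditions the alkenes and the trans-chlorohydrin tolerate.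

## Compound list
1 | 5-bromo-2-methylpent-2-ene | CC(C)=CCCBr | starting material
2 | lithium acetylide–ethylenediamine complex | [Li]C#C.NCCN | starting material
3 | 6-methylhept-5-en-1-yne | CC(C)=CCCC#C | intermediate
4 | methyl 2-(bromomethyl)acrylate | C=C(CBr)C(=O)OC | starting material
5 | [(1E)-2,6-dimethylhepta-1,5-dien-1-yl]dimethylalane | CC(C)=CCC/C(C)=C/[Al](C)C | intermediate
6 | methyl (4E)-5,9-dimethyl-2-methylidenedeca-4,8-dienoate | CC(C)=CCC/C(C)=C/CC(=C)C(=O)OC | intermediate
7 | (5E)-2,6,10-trimethyl-3-methylideneundeca-5,9-dien-2-ol | CC(C)=CCC/C(C)=C/CC(=C)C(C)(C)O | intermediate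
8 | (5E)-3-(bromomethyl)-2,6,10-trimethylundeca-2,5,9-triene | CC(C)=CCC/C(C)=C/CC(CBr)=C(C)C | intermediate
9 | methyl acetoacetate | CC(=O)CC(=O)OC | starting material
10 | methyl 2,4-dihydroxy-6-methylbenzoate | COC(=O)c1c(C)cc(O)cc1O | intermediate
11 | methyl 2,4-bis(methoxymethoxy)-6-methylbenzoate | COCOc1cc(C)c(C(=O)OC)c(OCOC)c1 | intermediate
12 | methyl 2,4-bis(methoxymethoxy)-6-[(5E)-6,10-dimethyl-3-(propan-2-ylidene)undeca-5,9-dien-1-yl]benzoate | CC(C)=CCC/C(C)=C/CC(CCc1cc(OCOC)cc(OCOC)c1C(=O)OC)=C(C)C | intermediate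
13 | N-methoxy-N-methylacetamide | CC(=O)N(C)OC | starting material
14 | methyl 2,4-bis(methoxymethoxy)-6-[(7E)-8,12-dimethyl-2-oxo-5-(propan-2-ylidene)trideca-7,11-dien-3-yl]benzoate (racemic) | CC(C)=CCC/C(C)=C/CC(CC(C(C)=O)c1cc(OCOC)cc(OCOC)c1C(=O)OC)=C(C)C | intermediate
15 | 6,8-bis(methoxymethoxy)-4-R*-naphthalene-1,3-diol | CC(C)=CCC/C(C)=C/CC(Cc1c(O)cc(O)c2c(OCOC)cc(OCOC)cc12)=C(C)C | intermediate
16 | 2-chloro-6,8-bis(methoxymethoxy)-4-R*-naphthalene-1,3-diol | CC(C)=CCC/C(C)=C/CC(Cc1c(O)c(Cl)c(O)c2c(OCOC)cc(OCOC)cc12)=C(C)C | intermediate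
17 | (4S)-2-chloro-3,4-dihydroxy-6,8-bis(methoxymethoxy)-4-R*-naphthalen-1(4H)-one | CC(C)=CCC/C(C)=C/CC(C[C@@]1(O)C(O)=C(Cl)C(=O)c2c(OCOC)cc(OCOC)cc21)=C(C)C | intermediate
18 | (2S,4S)-2-chloro-4-hydroxy-6,8-bis(methoxymethoxy)-2-methyl-4-R*-naphthalene-1,3(2H,4H)-dione | CC(C)=CCC/C(C)=C/CC(C[C@@]1(O)C(=O)[C@@](C)(Cl)C(=O)c2c(OCOC)cc(OCOC)cc21)=C(C)C | intermediate
19 | (2R,3S)-2-chloro-3-hydroxy-6,8-bis(methoxymethoxy)-2-methyl-3-R*-2,3-dihydronaphthalene-1,4-dione | CC(C)=CCC/C(C)=C/CC(C[C@]1(O)C(=O)c2cc(OCOC)cc(OCOC)c2C(=O)[C@]1(C)Cl)=C(C)C | intermediate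
20 | (2R,3S)-2-chloro-3,6,8-trihydroxy-2-methyl-3-R*-2,3-dihydronaphthalene-1,4-dione (CNP0351608.1) | CC(C)=CCC/C(C)=C/CC(C[C@]1(O)C(=O)c2cc(O)cc(O)c2C(=O)[C@]1(C)Cl)=C(C)C | target

## Step count and risks
Total steps: 12. Longest linear sequence: 10 (steps 1–4, then 7–12).

**Step 10 (proposed new step).**
- Risks: low ee on a 1,3-diol that carries a 2-chloro substituent, product inhibition of Sc(III) by the acidic vinylogous acid, and slow turnover.
- Fallback (known chemistry), from 16 back to 17: 16 is deprotonated with KHMDS (1 equiv, THF, −78 °C) and oxidised with the same oxaziridine without a chiral catalyst (Davis oxidation).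
- This gives racemic 2-chloro-3,4-dihydroxy-6,8-bis(methoxymethoxy)-4-R*-naphthalen-1(4H)-one F1.
- Preparative SFC on a chiral stationary phase then separates 17 from the (4R)-2-chloro-3,4-dihydroxy-6,8-bis(methoxymethoxy)-4-R*-naphthalen-1(4H)-one F2, which is discarded.

**Step 11.**
- Risks: O-methylation of the weakly nucleophilic chloro-diketonate instead of quaternary C–C bond formation, and incomplete facial control.
- Fallback, from 17 back to 19: 17 is chlorinated once more (NCS, CH2Cl2, 0 °C) to (4S)-2,2-dichloro-4-hydroxy-6,8-bis(methoxymethoxy)-4-R*-naphthalene-1,3(2H,4H)-dione F3, which has no C2 stereocentre.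
- Heating in toluene effects the same α-ketol shift and gives (3S)-2,2-dichloro-3-hydroxy-6,8-bis(methoxymethoxy)-3-R*-2,3-dihydronaphthalene-1,4-dione F4.
- Me2CuLi (−78 °C) reduces one C–Cl bond to the α-chloro enolate of a simple ketone, which alkylates reliably on carbon.
- MeI then enters anti to the neighbouring R* to give 19, which is deprotected as in the second half of step 12.

**Step 8.**
- Risks: sluggish lithiation and acylation of the secondary benzylic position, and self-condensation.
- Fallback, from 11 back to 14 (step 7 is bypassed): the order of the two benzylic bond formations is reversed.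
- The primary toluate anion of 11 (LDA, THF, −78 °C) is acylated with 13 to give methyl 2,4-bis(methoxymethoxy)-6-(2-oxopropyl)benzoate F5.
- Its doubly activated benzylic carbon is deprotonated irreversibly (NaH, THF, 0 °C) and alkylated with 8 to give 14.

## Further compounds
F1 | step 10 | racemic 2-chloro-3,4-dihydroxy-6,8-bis(methoxymethoxy)-4-R*-naphthalen-1(4H)-one | CC(C)=CCC/C(C)=C/CC(CC1(O)C(O)=C(Cl)C(=O)c2c(OCOC)cc(OCOC)cc21)=C(C)C
F2 | step 10 | (4R)-2-chloro-3,4-dihydroxy-6,8-bis(methoxymethoxy)-4-R*-naphthalen-1(4H)-one | CC(C)=CCC/C(C)=C/CC(C[C@]1(O)C(O)=C(Cl)C(=O)c2c(OCOC)cc(OCOC)cc21)=C(C)C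
F3 | step 11 | (4S)-2,2-dichloro-4-hydroxy-6,8-bis(methoxymethoxy)-4-R*-naphthalene-1,3(2H,4H)-dione | CC(C)=CCC/C(C)=C/CC(C[C@@]1(O)C(=O)C(Cl)(Cl)C(=O)c2c(OCOC)cc(OCOC)cc21)=C(C)C
F4 | step 11 | (3S)-2,2-dichloro-3-hydroxy-6,8-bis(methoxymethoxy)-3-R*-2,3-dihydronaphthalene-1,4-dione | CC(C)=CCC/C(C)=C/CC(C[C@]1(O)C(=O)c2cc(OCOC)cc(OCOC)c2C(=O)C1(Cl)Cl)=C(C)C
F5 | step 8 | methyl 2,4-bis(methoxymethoxy)-6-(2-oxopropyl)benzoate | COCOc1cc(CC(C)=O)c(C(=O)OC)c(OCOC)c1
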